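**Strategy**

The target is cut at the three C3–aryl bonds of its trans-dihydrobenzofurans (ring B with the styryl arm, 2R,3R; central ring A, 2S,3S; outer ring C, 2R,3R), which reduces it to one 4-bromo-2-aryl-2,3-dihydrobenzofuran-3-carboxylate, needed in both mirror forms. The feature used is the C3–C3a bond of ring B with its trans C2/C3 pair: it corresponds to a 2-arylchroman-4-one whose single stereocentre C2 comes from catalytic conjugate arylation. Iodine(III) in orthoformate shifts C4a from C4 to C3, which in one operation contracts the pyranone, forms C3–C3a, places the carboxylate trans and leaves a carbon that departs when C3 is arylated. Precursor: (2R)-5-bromo-7-methoxy-2-(4-methoxyphenyl)chroman-4-one.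

Key step: step 6

Remark (assumption): the facial sense of the Pd/PyOx conjugate arylation of chromone 5 is taken to follow the cyclic-enone model ((S)-ligand gives 2R); if the first run shows the opposite sense, the ligand enantiomers of steps 4 and 5 are exchanged and nothing else changes.

Remark (stereochemistry): the C3 centre made in steps 6 and 7 becomes a planar radical in steps 12–14; the final C3 configuration of every ring is set there, trans to the C2 aryl group that comes from steps 4 and 5.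

**Route**

Step 1
Reactants: 1 1-bromo-3,5-dimethoxybenzene
Product: 2 1-(2-bromo-4,6-dimethoxyphenyl)ethan-1-one
Conditions: AcCl (1.1 equiv), AlCl3 (1.2 equiv), CH2Cl2, 0 °C
Reagents that add atoms: acetyl chloride, CC(Cl)=O
Why: Friedel–Crafts acylation; the two positions ortho to bromine are equivalent (each para to one methoxy group) and are favoured over the site flanked by two methoxy groups, so the ketone regiochemistry is secured by the symmetrical starting material, which a direct acylation of a bromo-methoxyphenol with two different ortho sites would not do.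

Step 2
Reactants: 2 1-(2-bromo-4,6-dimethoxyphenyl)ethan-1-one
Product: 3 1-(2-bromo-6-hydroxy-4-methoxyphenyl)ethan-1-one
Conditions: BCl3 (1.2 equiv), CH2Cl2, −78 → 0 °C; aq. work-up
Reagents that add atoms: none
Why: Chelation-controlled Lewis-acid ether cleavage; boron held between the carbonyl oxygen and the ortho methoxy oxygen removes only that methyl group and leaves the para methoxy group and the bromide.

Step 3
Reactants: 3 1-(2-bromo-6-hydroxy-4-methoxyphenyl)ethan-1-one
Product: 5 5-bromo-7-methoxy-4H-chromen-4-one, via enaminone 4 (not isolated)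
Conditions: Me2NCH(OMe)2, PhMe, 100 °C; then conc. HCl, CH2Cl2, 40 °C
Reagents that add atoms: N,N-dimethylformamide dimethyl acetal, COC(OC)N(C)C
Why: Enaminone chromone synthesis; condensation of the methyl ketone with the amide acetal, then acid-induced addition of the phenol to the enaminone and loss of dimethylamine closes the pyranone.

Step 4
Reactants: 5 5-bromo-7-methoxy-4H-chromen-4-one; 6 4-methoxyphenylboronic acid
Product: 7 (2R)-5-bromo-7-methoxy-2-(4-methoxyphenyl)chroman-4-one
Conditions: Pd(OCOCF3)2 (5 mol%), (S)-t-BuPyOx (6 mol%), NH4PF6 (30 mol%), H2O (5 equiv), ClCH2CH2Cl, 60 °C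
Reagents that add atoms: none
Why: Pd(II)-catalysed asymmetric conjugate addition of an arylboronic acid to a chromone; the tert-butyl group of the pyridine-oxazoline ligand blocks one enone face during aryl-palladium insertion and so sets C2 as R, and phosphine-free Pd(II) should leave the aryl bromide alone.

Step 5
Reactants: 5 5-bromo-7-methoxy-4H-chromen-4-one; 6 4-methoxyphenylboronic acid
Product: 8 (2S)-5-bromo-7-methoxy-2-(4-methoxyphenyl)chroman-4-one
Conditions: Pd(OCOCF3)2 (5 mol%), (R)-t-BuPyOx (6 mol%), NH4PF6 (30 mol%), H2O (5 equiv), ClCH2CH2Cl, 60 °C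
Reagents that add atoms: none
Why: The same Pd(II)-catalysed asymmetric conjugate arylation with the mirror-image ligand should give the antipode, which is needed for ring A (2S).

Step 6
Reactants: 7 (2R)-5-bromo-7-methoxy-2-(4-methoxyphenyl)chroman-4-one
Product: 12 methyl (2R,3R)-4-bromo-6-methoxy-2-(4-methoxyphenyl)-2,3-dihydrobenzofuran-3-carboxylate, via enol ether 9 (not isolated), via ketal iodane 10 (not isolated), via orthoester 11 (not isolated)
Conditions: PhI(OAc)2 (1.2 equiv), conc. H2SO4 (0.5 equiv), HC(OMe)3, 0 °C → rt; then H2O, NaHCO3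
Reagents that add atoms: trimethyl orthoformate, COC(OC)OC; water, O
Why: Acid and orthoformate turn ketone 7 into enol ether 9; its C3 attacks iodine(III) on the face opposite the pseudo-equatorial C2 aryl group and methanol capture gives ketal iodane 10, whose equatorial C3–I bond is antiperiplanar to the ring bond C4–C4a, so aryl carbon C4a shifts from C4 to C3 as iodobenzene leaves and the dimethoxycarbenium ion at old C4 is caught as orthoester 11, which the aqueous quench hydrolyses to ester 12. The closest known reaction is the thallium(III)- or iodine(III)-mediated oxidative ring contraction of flavanones to trans-2-aryl-2,3-dihydrobenzofuran-3-carboxylates, a semipinacol-type 1,2-aryl shift. The five-membered ring is not closed by a cyclisation; it arises by contraction of the pyranone through a bridged arenium (phenonium-like) transition state that forms C3–C3a while C4–C4a breaks. The new centre C3 is controlled by C2: anti addition of iodine followed by invertive migration puts the carboxylate trans to the C2 aryl group, the epimerisable ester would converge on the same isomer, and C2 itself is not touched. The step needs C4a migration to beat both the 1,2-shift of the 4-methoxyphenyl group (isoflavone) and elimination to the flavone. This is secured by the two methoxy groups on C4 that stabilise the cation left behind, by the 7-methoxy group para and O1 ortho to C4a, and by the diequatorial conformer of 10, in which only C4–C4a is anti to C–I.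

Step 7
Reactants: 8 (2S)-5-bromo-7-methoxy-2-(4-methoxyphenyl)chroman-4-one
Product: 16 methyl (2S,3S)-4-bromo-6-methoxy-2-(4-methoxyphenyl)-2,3-dihydrobenzofuran-3-carboxylate, via enol ether 13 (not isolated), via ketal iodane 14 (not isolated), via orthoester 15 (not isolated)
Conditions: PhI(OAc)2 (1.2 equiv), conc. H2SO4 (0.5 equiv), HC(OMe)3, 0 °C → rt; then H2O, NaHCO3
Reagents that add atoms: trimethyl orthoformate, COC(OC)OC; water, O
Why: The same iodine(III) oxidative ring contraction on the antipode must behave identically and should give the mirror-image trans ester for ring A.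

Step 8
Reactants: 12 methyl (2R,3R)-4-bromo-6-methoxy-2-(4-methoxyphenyl)-2,3-dihydrobenzofuran-3-carboxylate
Product: 17 (2R,3R)-4-bromo-6-methoxy-2-(4-methoxyphenyl)-2,3-dihydrobenzofuran-3-carboxylic acid
Conditions: LiOH·H2O (3 equiv), THF/MeOH/H2O, rt; then 1 M HCl
Reagents that add atoms: lithium hydroxide, [Li+].[OH-]
Why: Ester saponification; the trans ester is the thermodynamic epimer, and ring opening by β-elimination of O1 is disfavoured because the enolate π-system is orthogonal to the in-plane C2–O bond.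

Step 9
Reactants: 16 methyl (2S,3S)-4-bromo-6-methoxy-2-(4-methoxyphenyl)-2,3-dihydrobenzofuran-3-carboxylate
Product: 18 (2S,3S)-4-bromo-6-methoxy-2-(4-methoxyphenyl)-2,3-dihydrobenzofuran-3-carboxylic acid
Conditions: LiOH·H2O (3 equiv), THF/MeOH/H2O, rt; then 1 M HCl
Reagents that add atoms: lithium hydroxide, [Li+].[OH-]
Why: Ester saponification as in step 8, on the mirror-image compound.

Step 10
Reactants: 17 (2R,3R)-4-bromo-6-methoxy-2-(4-methoxyphenyl)-2,3-dihydrobenzofuran-3-carboxylic acid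
Product: 19 1,3-dioxoisoindolin-2-yl (2R,3R)-4-bromo-6-methoxy-2-(4-methoxyphenyl)-2,3-dihydrobenzofuran-3-carboxylate
Conditions: N-hydroxyphthalimide (1.1 equiv), DIC (1.1 equiv), DMAP (10 mol%), CH2Cl2, rt
Reagents that add atoms: N-hydroxyphthalimide, O=C1c2ccccc2C(=O)N1O
Why: Carbodiimide (Steglich-type) esterification gives the isolable redox-active ester; C2 is not involved and C3 is replaced in the coupling anyway.

Step 11
Reactants: 18 (2S,3S)-4-bromo-6-methoxy-2-(4-methoxyphenyl)-2,3-dihydrobenzofuran-3-carboxylic acid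
Product: 20 1,3-dioxoisoindolin-2-yl (2S,3S)-4-bromo-6-methoxy-2-(4-methoxyphenyl)-2,3-dihydrobenzofuran-3-carboxylate
Conditions: N-hydroxyphthalimide (1.1 equiv), DIC (1.1 equiv), DMAP (10 mol%), CH2Cl2, rt
Reagents that add atoms: N-hydroxyphthalimide, O=C1c2ccccc2C(=O)N1O
Why: Carbodiimide (Steglich-type) esterification as in step 10, on the mirror-image acid.

Step 12
Reactants: 1 1-bromo-3,5-dimethoxybenzene; 19 1,3-dioxoisoindolin-2-yl (2R,3R)-4-bromo-6-methoxy-2-(4-methoxyphenyl)-2,3-dihydrobenzofuran-3-carboxylate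
Product: 23 (2R,3R)-4-bromo-3-(3,5-dimethoxyphenyl)-6-methoxy-2-(4-methoxyphenyl)-2,3-dihydrobenzofuran (ring C bromide), via aryllithium 21 (not isolated), via arylzinc chloride 22 (not isolated)
Conditions: 1, t-BuLi (2.0 equiv), THF, −78 °C; ZnCl2, −78 °C → rt; then 19 (0.5 equiv), NiCl2·glyme (20 mol%), 4,4′-di-tert-butyl-2,2′-bipyridine (40 mol%), THF/DMF, 0 °C → rt
Reagents that add atoms: none
Why: Nickel-catalysed decarboxylative Negishi-type arylation of a redox-active ester; electron transfer from aryl-nickel(I) breaks 19 into CO2, phthalimide anion and the planar benzylic C3 radical, which aryl-nickel captures on the face away from the C2 aryl group so that reductive elimination sets C3 trans (3R), while reduction of the ester should be much faster than insertion into the hindered C4–Br bond, and the reaction is quenched once 19 is consumed.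

Step 13
Reactants: 23 (2R,3R)-4-bromo-3-(3,5-dimethoxyphenyl)-6-methoxy-2-(4-methoxyphenyl)-2,3-dihydrobenzofuran; 20 1,3-dioxoisoindolin-2-yl (2S,3S)-4-bromo-6-methoxy-2-(4-methoxyphenyl)-2,3-dihydrobenzofuran-3-carboxylate
Product: 26 (2S,3S)-4-bromo-3-[(2R,3R)-3-(3,5-dimethoxyphenyl)-6-methoxy-2-(4-methoxyphenyl)-2,3-dihydrobenzofuran-4-yl]-6-methoxy-2-(4-methoxyphenyl)-2,3-dihydrobenzofuran (rings A–C bromide), via aryllithium 24 (not isolated), via arylzinc chloride 25 (not isolated)
Conditions: 23 (1.5 equiv), t-BuLi (3.0 equiv), THF, −78 °C; ZnCl2, −78 °C → rt; then 20 (1.0 equiv), NiCl2·glyme (20 mol%), 4,4′-di-tert-butyl-2,2′-bipyridine (40 mol%), THF/DMF, 0 °C → rt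
Reagents that add atoms: none
Why: The same decarboxylative Negishi-type arylation with the ring-C arylzinc and the mirror-image ester; the C3 radical of ring A is captured anti to its own C2 aryl group, which alone decides the new centre (3S), and lithium–bromine exchange at −78 °C with immediate transfer to zinc should leave the benzylic C–H bonds and the ring-C stereocentres untouched.

Step 14
Reactants: 26 rings A–C bromide; 19 1,3-dioxoisoindolin-2-yl (2R,3R)-4-bromo-6-methoxy-2-(4-methoxyphenyl)-2,3-dihydrobenzofuran-3-carboxylate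
Product: 29 (2R,3R)-4-bromo-3-{(2S,3S)-3-[(2R,3R)-3-(3,5-dimethoxyphenyl)-6-methoxy-2-(4-methoxyphenyl)-2,3-dihydrobenzofuran-4-yl]-6-methoxy-2-(4-methoxyphenyl)-2,3-dihydrobenzofuran-4-yl}-6-methoxy-2-(4-methoxyphenyl)-2,3-dihydrobenzofuran (rings B–A–C bromide), via aryllithium 27 (not isolated), via arylzinc chloride 28 (not isolated)
Conditions: 26 (1.5 equiv), t-BuLi (3.0 equiv), THF, −78 °C; ZnCl2, −78 °C → rt; then 19 (1.0 equiv), NiCl2·glyme (20 mol%), 4,4′-di-tert-butyl-2,2′-bipyridine (40 mol%), THF/DMF, 0 °C → rt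
Reagents that add atoms: none
Why: A third decarboxylative Negishi-type arylation; the ring-B C3 radical from 19 is captured by the ring-A aryl-nickel species anti to the C2 aryl group of ring B, giving the trans (2R,3R) ring B and keeping its C4 bromide for the last carbon–carbon bond.

Step 15
Reactants: 29 rings B–A–C bromide; 30 3,4-dimethoxystyrene
Product: 31 (2R,3R)-4-[(E)-2-(3,4-dimethoxyphenyl)ethenyl]-3-{(2S,3S)-3-[(2R,3R)-3-(3,5-dimethoxyphenyl)-6-methoxy-2-(4-methoxyphenyl)-2,3-dihydrobenzofuran-4-yl]-6-methoxy-2-(4-methoxyphenyl)-2,3-dihydrobenzofuran-4-yl}-6-methoxy-2-(4-methoxyphenyl)-2,3-dihydrobenzofuran (decamethyl ether of the target)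
Conditions: Pd2(dba)3 (2.5 mol%), [(t-Bu)3PH]BF4 (10 mol%), Cy2NMe (1.5 equiv), 1,4-dioxane, 80 °C
Reagents that add atoms: none
Why: Mizoroki–Heck reaction; the bulky electron-rich phosphine allows oxidative addition into the ortho-substituted bromide, and syn insertion at the terminal styrene carbon followed by syn β-hydride elimination gives the E-stilbene without touching the six sp3 stereocentres.

Step 16
Reactants: 31 decamethyl ether of the target
Product: 32 CNP0099535.1 (target)
Conditions: BBr3 (30 equiv), CH2Cl2, −78 → 0 °C; then MeOH, H2O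
Reagents that add atoms: none
Why: Lewis-acid cleavage of aryl methyl ethers (BBr3 demethylation); bromide attacks the methyl group of each boron-bound ether, so all ten O–CH3 bonds are broken while the C2–O ring bonds, the alkene and the stereocentres should remain at low temperature.

**Compound list**

1 | 1-bromo-3,5-dimethoxybenzene | COc1cc(Br)cc(OC)c1 | starting material
2 | 1-(2-bromo-4,6-dimethoxyphenyl)ethan-1-one | CC(=O)c1c(Br)cc(OC)cc1OC | intermediate
3 | 1-(2-bromo-6-hydroxy-4-methoxyphenyl)ethan-1-one | CC(=O)c1c(O)cc(OC)cc1Br | intermediate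
4 | (E)-1-(2-bromo-6-hydroxy-4-methoxyphenyl)-3-(dimethylamino)prop-2-en-1-one (enaminone, not isolated) | CN(C)/C=C/C(=O)c1c(O)cc(OC)cc1Br | intermediate
5 | 5-bromo-7-methoxy-4H-chromen-4-one | COc1cc(Br)c2c(c1)OC=CC2=O | intermediate
6 | 4-methoxyphenylboronic acid | COc1ccc(B(O)O)cc1 | starting material
7 | (2R)-5-bromo-7-methoxy-2-(4-methoxyphenyl)chroman-4-one | COc1cc2O[C@@H](c3ccc(OC)cc3)CC(=O)c2c(Br)c1 | intermediate
8 | (2S)-5-bromo-7-methoxy-2-(4-methoxyphenyl)chroman-4-one | COc1cc2O[C@H](c3ccc(OC)cc3)CC(=O)c2c(Br)c1 | intermediate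
9 | (2R)-5-bromo-4,7-dimethoxy-2-(4-methoxyphenyl)-2H-chromene (enol ether, not isolated) | COc1cc2O[C@@H](c3ccc(OC)cc3)C=C(OC)c2c(Br)c1 | intermediate
10 | (2S,3S)-3-[acetoxy(phenyl)-λ3-iodanyl]-5-bromo-4,4,7-trimethoxy-2-(4-methoxyphenyl)chromane (ketal iodane, not isolated; iodine trans to the C2 aryl group; C2 unchanged in space, only its CIP label changes) | COc1cc2O[C@@H](c3ccc(OC)cc3)[C@H](I(OC(C)=O)c3ccccc3)C(OC)(OC)c2c(Br)c1 | intermediate
11 | (2R,3R)-4-bromo-6-methoxy-2-(4-methoxyphenyl)-3-(trimethoxymethyl)-2,3-dihydrobenzofuran (orthoester, not isolated) | COC(OC)(OC)[C@@H]1c2c(Br)cc(OC)cc2O[C@H]1c1ccc(OC)cc1 | intermediate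
12 | methyl (2R,3R)-4-bromo-6-methoxy-2-(4-methoxyphenyl)-2,3-dihydrobenzofuran-3-carboxylate (trans) | COC(=O)[C@@H]1c2c(Br)cc(OC)cc2O[C@H]1c1ccc(OC)cc1 | intermediate
13 | (2S)-5-bromo-4,7-dimethoxy-2-(4-methoxyphenyl)-2H-chromene (enol ether, not isolated) | COc1cc2O[C@H](c3ccc(OC)cc3)C=C(OC)c2c(Br)c1 | intermediate
14 | (2R,3R)-3-[acetoxy(phenyl)-λ3-iodanyl]-5-bromo-4,4,7-trimethoxy-2-(4-methoxyphenyl)chromane (ketal iodane, not isolated; mirror image of 10) | COc1cc2O[C@H](c3ccc(OC)cc3)[C@@H](I(OC(C)=O)c3ccccc3)C(OC)(OC)c2c(Br)c1 | intermediate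
15 | (2S,3S)-4-bromo-6-methoxy-2-(4-methoxyphenyl)-3-(trimethoxymethyl)-2,3-dihydrobenzofuran (orthoester, not isolated) | COC(OC)(OC)[C@H]1c2c(Br)cc(OC)cc2O[C@@H]1c1ccc(OC)cc1 | intermediate
16 | methyl (2S,3S)-4-bromo-6-methoxy-2-(4-methoxyphenyl)-2,3-dihydrobenzofuran-3-carboxylate (trans) | COC(=O)[C@H]1c2c(Br)cc(OC)cc2O[C@@H]1c1ccc(OC)cc1 | intermediate
17 | (2R,3R)-4-bromo-6-methoxy-2-(4-methoxyphenyl)-2,3-dihydrobenzofuran-3-carboxylic acid | OC(=O)[C@@H]1c2c(Br)cc(OC)cc2O[C@H]1c1ccc(OC)cc1 | intermediate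
18 | (2S,3S)-4-bromo-6-methoxy-2-(4-methoxyphenyl)-2,3-dihydrobenzofuran-3-carboxylic acid | OC(=O)[C@H]1c2c(Br)cc(OC)cc2O[C@@H]1c1ccc(OC)cc1 | intermediate
19 | 1,3-dioxoisoindolin-2-yl (2R,3R)-4-bromo-6-methoxy-2-(4-methoxyphenyl)-2,3-dihydrobenzofuran-3-carboxylate | O=C(ON1C(=O)c2ccccc2C1=O)[C@@H]1c2c(Br)cc(OC)cc2O[C@H]1c1ccc(OC)cc1 | intermediate
20 | 1,3-dioxoisoindolin-2-yl (2S,3S)-4-bromo-6-methoxy-2-(4-methoxyphenyl)-2,3-dihydrobenzofuran-3-carboxylate | O=C(ON1C(=O)c2ccccc2C1=O)[C@H]1c2c(Br)cc(OC)cc2O[C@@H]1c1ccc(OC)cc1 | intermediate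
21 | (3,5-dimethoxyphenyl)lithium (not isolated) | [Li]c1cc(OC)cc(OC)c1 | intermediate
22 | (3,5-dimethoxyphenyl)zinc chloride (not isolated) | Cl[Zn]c1cc(OC)cc(OC)c1 | intermediate
23 | (2R,3R)-4-bromo-3-(3,5-dimethoxyphenyl)-6-methoxy-2-(4-methoxyphenyl)-2,3-dihydrobenzofuran (ring C bromide, trans) | Brc1cc(OC)cc2c1[C@@H](c1cc(OC)cc(OC)c1)[C@H](c1ccc(OC)cc1)O2 | intermediate
24 | [(2R,3R)-3-(3,5-dimethoxyphenyl)-6-methoxy-2-(4-methoxyphenyl)-2,3-dihydrobenzofuran-4-yl]lithium (not isolated) | [Li]c1cc(OC)cc2c1[C@@H](c1cc(OC)cc(OC)c1)[C@H](c1ccc(OC)cc1)O2 | intermediate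
25 | [(2R,3R)-3-(3,5-dimethoxyphenyl)-6-methoxy-2-(4-methoxyphenyl)-2,3-dihydrobenzofuran-4-yl]zinc chloride (not isolated) | Cl[Zn]c1cc(OC)cc2c1[C@@H](c1cc(OC)cc(OC)c1)[C@H](c1ccc(OC)cc1)O2 | intermediate
26 | (2S,3S)-4-bromo-3-[(2R,3R)-3-(3,5-dimethoxyphenyl)-6-methoxy-2-(4-methoxyphenyl)-2,3-dihydrobenzofuran-4-yl]-6-methoxy-2-(4-methoxyphenyl)-2,3-dihydrobenzofuran (rings A–C bromide) | COc1ccc([C@H]2Oc3cc(OC)cc(Br)c3[C@@H]2c2cc(OC)cc3c2[C@@H](c2cc(OC)cc(OC)c2)[C@H](c2ccc(OC)cc2)O3)cc1 | intermediate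
27 | aryllithium of 26 (lithium in place of bromine at C4 of ring A; not isolated) | COc1ccc([C@H]2Oc3cc(OC)cc([Li])c3[C@@H]2c2cc(OC)cc3c2[C@@H](c2cc(OC)cc(OC)c2)[C@H](c2ccc(OC)cc2)O3)cc1 | intermediate
28 | arylzinc chloride of 26 (ZnCl in place of bromine at C4 of ring A; not isolated) | COc1ccc([C@H]2Oc3cc(OC)cc([Zn]Cl)c3[C@@H]2c2cc(OC)cc3c2[C@@H](c2cc(OC)cc(OC)c2)[C@H](c2ccc(OC)cc2)O3)cc1 | intermediate
29 | (2R,3R)-4-bromo-3-{(2S,3S)-3-[(2R,3R)-3-(3,5-dimethoxyphenyl)-6-methoxy-2-(4-methoxyphenyl)-2,3-dihydrobenzofuran-4-yl]-6-methoxy-2-(4-methoxyphenyl)-2,3-dihydrobenzofuran-4-yl}-6-methoxy-2-(4-methoxyphenyl)-2,3-dihydrobenzofuran (rings B–A–C bromide) | COc1ccc([C@H]2Oc3cc(OC)cc([C@@H]4c5c(Br)cc(OC)cc5O[C@H]4c4ccc(OC)cc4)c3[C@@H]2c2cc(OC)cc3c2[C@@H](c2cc(OC)cc(OC)c2)[C@H](c2ccc(OC)cc2)O3)cc1 | intermediate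
30 | 3,4-dimethoxystyrene | C=Cc1ccc(OC)c(OC)c1 | starting material
31 | decamethyl ether of the target: 29 with (E)-2-(3,4-dimethoxyphenyl)ethenyl in place of bromine at C4 of ring B | COc1ccc([C@H]2Oc3cc(OC)cc([C@@H]4c5c(/C=C/c6ccc(OC)c(OC)c6)cc(OC)cc5O[C@H]4c4ccc(OC)cc4)c3[C@@H]2c2cc(OC)cc3c2[C@@H](c2cc(OC)cc(OC)c2)[C@H](c2ccc(OC)cc2)O3)cc1 | intermediate
32 | CNP0099535.1: 4-[(E)-2-{(2R,3R)-3-[(2S,3S)-3-[(2R,3R)-3-(3,5-dihydroxyphenyl)-6-hydroxy-2-(4-hydroxyphenyl)-2,3-dihydrobenzofuran-4-yl]-6-hydroxy-2-(4-hydroxyphenyl)-2,3-dihydrobenzofuran-4-yl]-6-hydroxy-2-(4-hydroxyphenyl)-2,3-dihydrobenzofuran-4-yl}ethenyl]benzene-1,2-diol | Oc1ccc([C@H]2Oc3cc(O)cc([C@@H]4c5c(/C=C/c6ccc(O)c(O)c6)cc(O)cc5O[C@H]4c4ccc(O)cc4)c3[C@@H]2c2cc(O)cc3c2[C@@H](c2cc(O)cc(O)c2)[C@H](c2ccc(O)cc2)O3)cc1 | target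

**Step count and risks**

Total steps: 16. Longest linear sequence: 12 (steps 1, 2, 3, 4, 6, 8, 10, 12, 13, 14, 15, 16).

Risk 1, step 6 (step 7 is the same reaction on the antipode and shares its fate). The 4-methoxyphenyl group on C2 may migrate instead of C4a, or the iodane may eliminate toward the flavone. Acid-induced ring opening before the ketone is masked would also erode the C2 purity. Fallback, from 7 back to 12: a Wolff ring contraction, which uses the same C4→C3 shift of C4a but passes through a carbene-free diazo pathway. Ketone 7 is trifluoroacetylated at C3 (LiHMDS, CF3CO2CH2CF3, THF, −78 °C) to give (2R)-5-bromo-7-methoxy-2-(4-methoxyphenyl)-3-(trifluoroacetyl)chroman-4-one F1. Detrifluoroacetylative diazo transfer (MsN3, Et3N, MeCN) then gives (2S)-5-bromo-3-diazo-7-methoxy-2-(4-methoxyphenyl)chroman-4-one F2 (C2 unchanged in space). Irradiation at 350 nm in methanol should move C4a from C4 to C3 and give the ketene [(2S)-4-bromo-6-methoxy-2-(4-methoxyphenyl)benzofuran-3(2H)-ylidene]methanone F3. Methanol adds to it to give 12 together with its cis epimer methyl (2R,3S)-4-bromo-6-methoxy-2-(4-methoxyphenyl)-2,3-dihydrobenzofuran-3-carboxylate F4, which NaOMe in MeOH equilibrates to trans 12.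

Risk 2, step 14 (step 13 is of the same kind but less crowded). Transfer of the bulky ortho-substituted aryl group to nickel and capture of the congested C3 radical may be slow, so that the radical dimerises or is reduced. The aryllithium may also be quenched by a benzylic C–H before zinc arrives, and excess arylzinc could begin to attack the aryl bromide. Fallback, from 26 back to 29, without any stoichiometric organometallic: copper-catalysed halogen exchange (CuI, NaI, trans-N,N′-dimethylcyclohexane-1,2-diamine, dioxane, 110 °C) converts 26 into the aryl iodide (2S,3S)-3-[(2R,3R)-3-(3,5-dimethoxyphenyl)-6-methoxy-2-(4-methoxyphenyl)-2,3-dihydrobenzofuran-4-yl]-4-iodo-6-methoxy-2-(4-methoxyphenyl)-2,3-dihydrobenzofuran F5. A nickel-catalysed decarboxylative cross-electrophile coupling of F5 with ester 19 (NiBr2·glyme, 4,4′-di-tert-butyl-2,2′-bipyridine, Zn dust, DMA, rt), in which nickel inserts into C–I in preference to C–Br, should then give 29.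

Risk 3, step 16. During the tenfold ether cleavage, adventitious HBr may protonate the stilbene and trigger Friedel–Crafts closure onto ring A, or a para-oxybenzylic C2–O bond may ionise and epimerise. Fallback, from 29 to 32, which removes the methyl groups before the alkene exists: BBr3 (CH2Cl2, −78 → 0 °C) on 29 gives the octaphenol bromide F6. Ac2O/pyridine gives the octaacetate bromide F7. A Heck reaction of F7 with commercial 3,4-diacetoxystyrene (Pd2(dba)3, [(t-Bu)3PH]BF4, Cy2NMe, dioxane, 80 °C) gives the decaacetate of the target F8. Catalytic NaOMe in MeOH at 0 °C under argon, followed by neutralisation with acidic resin, then releases 32 without any acid.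

**Further compounds**

F1 | step 6 | (2R)-5-bromo-7-methoxy-2-(4-methoxyphenyl)-3-(trifluoroacetyl)chroman-4-one (C3 epimers and enol form) | COc1cc2O[C@@H](c3ccc(OC)cc3)C(C(=O)C(F)(F)F)C(=O)c2c(Br)c1
F2 | step 6 | (2S)-5-bromo-3-diazo-7-methoxy-2-(4-methoxyphenyl)chroman-4-one | COc1cc2O[C@@H](c3ccc(OC)cc3)C(=[N+]=[N-])C(=O)c2c(Br)c1
F3 | step 6 | [(2S)-4-bromo-6-methoxy-2-(4-methoxyphenyl)benzofuran-3(2H)-ylidene]methanone (ketene, not isolated) | O=C=C1c2c(Br)cc(OC)cc2O[C@H]1c1ccc(OC)cc1
F4 | step 6 | methyl (2R,3S)-4-bromo-6-methoxy-2-(4-methoxyphenyl)-2,3-dihydrobenzofuran-3-carboxylate (cis) | COC(=O)[C@H]1c2c(Br)cc(OC)cc2O[C@H]1c1ccc(OC)cc1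
F5 | step 14 | (2S,3S)-3-[(2R,3R)-3-(3,5-dimethoxyphenyl)-6-methoxy-2-(4-methoxyphenyl)-2,3-dihydrobenzofuran-4-yl]-4-iodo-6-methoxy-2-(4-methoxyphenyl)-2,3-dihydrobenzofuran | COc1ccc([C@H]2Oc3cc(OC)cc(I)c3[C@@H]2c2cc(OC)cc3c2[C@@H](c2cc(OC)cc(OC)c2)[C@H](c2ccc(OC)cc2)O3)cc1
F6 | step 16 | octaphenol bromide (29 with all eight methyl groups removed) | Oc1ccc([C@H]2Oc3cc(O)cc([C@@H]4c5c(Br)cc(O)cc5O[C@H]4c4ccc(O)cc4)c3[C@@H]2c2cc(O)cc3c2[C@@H](c2cc(O)cc(O)c2)[C@H](c2ccc(O)cc2)O3)cc1
F7 | step 16 | octaacetate of F6 | CC(=O)Oc1ccc([C@H]2Oc3cc(OC(C)=O)cc([C@@H]4c5c(Br)cc(OC(C)=O)cc5O[C@H]4c4ccc(OC(C)=O)cc4)c3[C@@H]2c2cc(OC(C)=O)cc3c2[C@@H](c2cc(OC(C)=O)cc(OC(C)=O)c2)[C@H](c2ccc(OC(C)=O)cc2)O3)cc1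
F8 | step 16 | decaacetate of the target | CC(=O)Oc1ccc([C@H]2Oc3cc(OC(C)=O)cc([C@@H]4c5c(/C=C/c6ccc(OC(C)=O)c(OC(C)=O)c6)cc(OC(C)=O)cc5O[C@H]4c4ccc(OC(C)=O)cc4)c3[C@@H]2c2cc(OC(C)=O)cc3c2[C@@H](c2cc(OC(C)=O)cc(OC(C)=O)c2)[C@H](c2ccc(OC(C)=O)cc2)O3)cc1
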